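(Readings and results are calculated from invented constants.)

Start from the products: target and uncatalysed product both grow through the alpha and gamma runs, and you want to know what stands at the end of Saturday's and Friday's flasks.

| flask | starting material | coupling partner | catalyst | remark | time |
|---|---|---|---|---|---|
| alpha | 0.026 M | 1.5 equiv | 0.79 mol% | run made earlier |  |
| gamma | 0.026 M | 2.2 equiv | 0.79 mol% | run made earlier |  |
| Saturday's | 0.026 M | 3.00 equiv | 0.79 mol% |  | 2.0 min |
| Friday's | 0.026 M | 3.00 equiv | 0.79 mol% |  | 2.5 min |

| run | time / s | starting material / % | target / % | uncatalysed product / % |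
|---|---|---|---|---|
| alpha | 10.0 | 91.7 | 4.8 | 0.8 |
| alpha | 15.0 | 88.1 | 7.4 | 2.4 |
| alpha | 25.0 | 80.6 | 11.2 | 2.9 |
| alpha | 40.0 | 75.1 | 15.7 | 5.0 |
| alpha | 80.0 | 58.0 | 24.1 | 7.6 |
| gamma | 12.0 | 87.1 | 7.0 | 2.1 |
| gamma | 25.0 | 76.2 | 13.2 | 5.2 |
| gamma | 40.0 | 65.5 | 18.7 | 5.5 |
| gamma | 50.0 | 63.4 | 22.1 | 6.3 |
| gamma | 60.0 | 56.2 | 23.8 | 8.8 |
| gamma | 80.0 | 48.1 | 29.0 | 10.5 |

(standard deviation of a reading: 1 percentage point)

- what was read earlier has a scatter of 1 percentage point, one standard deviation

1. which of these there is most of at the end, counted by the starting material in it, Saturday's (starting material / uncatalysed product / target)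
2. which of these there is most of at the end, counted by the starting material in it, Friday's (starting material / uncatalysed product / target)
3. the largest of these amounts at the end, in percent of the starting material charged, Saturday's
4. the largest of these amounts at the end, in percent of the starting material charged, Friday's

The bench rule for a reagent in excess is to freeze it and call the starting material pseudo-first-order. Its border lies in one ratio: in Saturday's and Friday's, full conversion at one partner each costs a third of the coupling partner, so the freeze is rough.

Freeze the ratio of the products instead. If both paths go as starting material times partner, the catalyst stands, and neither path runs back, both cancel from the product ratio, however far they have fallen. Alpha's last reading gives 3.17 at 1.5 equiv and gamma's gives 2.76 at 2.2 equiv. The scatter is 1 percentage point on readings as small as 7.6 %, so you may pool them. Target per uncatalysed product, the selectivity factor, is S = 2.93. Gamma's last reading also leaves 12.4 % of the charge unseen, and I freeze that too.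

Decay constant of starting material: alpha 0.00681 s⁻¹, gamma 0.00915 s⁻¹, straight on to 3.00 equiv: 0.0118 s⁻¹

Fraction left: Saturday's 24.2 %, Friday's 17.0 %

Target = (charge − left − unseen) × S/(1+S): Saturday's 47.3 %, Friday's 52.7 %

So by my reckoning target leads in both flasks.

The forecast names target and target too, but stands lower than my reckoning, at 37 % for Saturday's and 40 % for Friday's: “Target leads in both, shaded down slightly for possible degradation.”

The simulation gives target at 45.8 % in Saturday's and target at 49.8 % in Friday's, with 3.02 and 2.98 target per uncatalysed product.

    starting material + coupling partner + catalyst ⇌ target + catalyst, rate k1*[starting material]*[coupling partner]*[catalyst] forward; the back reaction follows from the equilibrium constant (K = 200 M⁻¹, k = 520 M⁻² s⁻¹)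
    2 starting material → self-condensation product (k = 0.0570 M⁻¹ s⁻¹)
    2 starting material → homo dimer (k = 6.10 × 10⁻⁵ M⁻¹ s⁻¹)
    starting material + coupling partner → uncatalysed product (k = 0.0340 M⁻¹ s⁻¹)

Friday's has not come to rest at 2.50 min, with 21.4 % starting material standing. At ten times the time, 25.0 min, that is down to 3.53 %, uncatalysed product has gone from 16.7 % to 30.4 %, and target has moved from 49.8 % to 52.4 %, having stood at 58.6 % at 10 min. At 25.0 min the ratio of target to uncatalysed product is 1.72, so in Friday's S serves at 2.50 min and not at 25.0 min. In the scheme the target step runs both ways.

In the scheme the forward target step, and with it S, goes with the catalyst amount, which at a fixed loading follows the starting material. For Friday's recipe at 0.010 M that gives S × 0.010 M/0.026 M = 1.13. The computed flask holds 13.9 % target to 11.7 % uncatalysed product, a ratio of 1.19, with starting material on top at 63.4 %.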